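**Route outline**

- Retrosynthesis: the three acids are unmasked from methyl esters and C16=C17 comes from a Wittig reaction. Ring D is cut at C16–C13 (hydroacylation) and at C8–C15 ([3,3] shift from a C13 carbinol). Ring C goes back to an anisole (Birch), ring B is cut at C6–C8 (enolate arylation), and ring A at C5–C10 and C1–C10 (Michael addition, alkylation).
- Forward: the future ring C is present from the outset as an anisole. Ring A is built on the arylacetate (SN2, then 6-exo Michael) and ring B by Pd α-arylation. Ring C is then dearomatised, the C15–C16 unit is transferred to C8, and ring D is closed last; C17 and the 15-hydroxyl follow.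
- Enabling feature: in ring C the fully substituted C8 and the CH carbon C13 are separated only by C14, and ring D ties them together through C15–C16. A hydroxyl on C13 next to a C8=C14 double bond is therefore an allylic handle from which a two-carbon acyl chain can migrate to C8 in a [3,3] shift. The double bond this leaves at C13=C14 is the one onto which C16 later closes.
- Stereochemistry: C4 by enzymatic desymmetrisation; C5 and C10 from the chair Michael closure relative to C4; C6 and C9 by equilibration; the C13 carbinol by CBS reduction, relayed suprafacially to C8; C13 by the bridging ring closure; C15 by exo hydride delivery.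

Key step: step 15

Assumption: pig liver esterase is taken to give the (S)-half-ester of the 3-chloropropyl methylmalonate (the sense known for short 2-alkyl chains), so the ester arm is the one reduced.

Gibberellane locants (C1–C20) are used for all intermediates; "cis/trans" refer to the ring named.

**Step 1**
Reactants: 1 dimethyl 2-methylmalonate; 2 1-bromo-3-chloropropane
Product: 3 dimethyl 2-(3-chloropropyl)-2-methylmalonate
Conditions: NaH, DMF, 0 °C to rt
Reagents that add atoms: none
Why: Malonate C-alkylation (SN2) should occur at the bromide end of 2 because bromide is the better leaving group, and the tertiary malonate cannot alkylate twice.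

**Step 2**
Reactants: 3 dimethyl 2-(3-chloropropyl)-2-methylmalonate
Product: 4 (S)-5-chloro-2-(methoxycarbonyl)-2-methylpentanoic acid
Conditions: pig liver esterase, 0.1 M phosphate buffer pH 7.5, 10% DMSO, 25 °C, pH held with 1 M NaOH; then HCl to pH 2
Reagents that add atoms: water, O
Why: Enzymatic desymmetrisation of a prochiral 2,2-disubstituted malonate should set the C4 quaternary centre, the esterase telling the two ester groups apart by binding methyl and 3-chloropropyl in pockets of different size; the ee can be raised by crystallising an amine salt of 4.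

**Step 3**
Reactants: 4 (S)-5-chloro-2-(methoxycarbonyl)-2-methylpentanoic acid
Product: 5 (R)-5-chloro-2-(hydroxymethyl)-2-methylpentanoic acid
Conditions: LiOH (1.0 equiv), MeOH, evaporate; LiBH4, THF, 0 °C to rt; then 1 M HCl
Reagents that add atoms: none
Why: LiBH4 reduces the methyl ester while the lithium carboxylate is inert (chemoselective hydride reduction), so the ester arm becomes the future C5 and the acid arm the future C19; the descriptor changes to R only because the priorities change.

**Step 4**
Reactants: 5 (R)-5-chloro-2-(hydroxymethyl)-2-methylpentanoic acid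
Product: 6 methyl (R)-5-chloro-2-(hydroxymethyl)-2-methylpentanoate
Conditions: Me3SiCHN2, PhMe/MeOH 4:1, 0 °C
Reagents that add atoms: (trimethylsilyl)diazomethane, C[Si](C)(C)C=[N+]=[N-]
Why: Diazoalkane O-methylation of the hindered acid is neutral, so neither the alcohol nor the primary chloride (lactonisation) interferes.

**Step 5**
Reactants: 6 methyl (R)-5-chloro-2-(hydroxymethyl)-2-methylpentanoate
Product: 7 methyl (R)-5-chloro-2-formyl-2-methylpentanoate
Conditions: Dess–Martin periodinane, CH2Cl2, rt
Reagents that add atoms: none
Why: Dess–Martin oxidation of the neopentyl primary alcohol stops at the aldehyde, which has no α-hydrogen and so cannot epimerise.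

**Step 6**
Reactants: 7 methyl (R)-5-chloro-2-formyl-2-methylpentanoate; 8 methyl (triphenylphosphoranylidene)acetate
Product: 9 dimethyl (R,E)-4-(3-chloropropyl)-4-methylpent-2-enedioate
Conditions: PhMe, 90 °C
Reagents that add atoms: none
Why: Wittig olefination with the stabilised ylide should give the E-enoate and brings in C6 and C7.

**Step 7**
Reactants: 9 dimethyl (R,E)-4-(3-chloropropyl)-4-methylpent-2-enedioate
Product: 10 dimethyl (R,E)-4-(3-iodopropyl)-4-methylpent-2-enedioate
Conditions: NaI, acetone, reflux
Reagents that add atoms: sodium iodide, [Na+].[I-]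
Why: Finkelstein exchange, driven by precipitation of NaCl, turns the sluggish primary chloride into the iodide needed for C-alkylation.

**Step 8**
Reactants: 11 2-(2-bromo-4-methoxyphenyl)acetic acid
Product: 12 methyl 2-(2-bromo-4-methoxyphenyl)acetate
Conditions: MeOH, H2SO4 (cat.), reflux
Reagents that add atoms: methanol, CO
Why: Fischer esterification of an unhindered arylacetic acid in excess methanol.

**Step 9**
Reactants: 12 methyl 2-(2-bromo-4-methoxyphenyl)acetate; 10 dimethyl (R,E)-4-(3-iodopropyl)-4-methylpent-2-enedioate
Product: 14 ring A triester dimethyl 1-(2-bromo-4-methoxyphenyl)-2-(2-methoxy-2-oxoethyl)-3-methylcyclohexane-1,3-dicarboxylate, via acyclic alkylated triester 13 (not isolated)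
Conditions: KN(SiMe3)2 (1.05 equiv), THF, −78 to 0 °C; then KOt-Bu (0.3 equiv), THF, rt
Reagents that add atoms: none
Why: Enolate SN2 alkylation at the primary iodide (the enoate β-carbon is neopentyl and slower) is followed by 6-exo-trig intramolecular Michael addition, a tandem SN2–Michael annulation; the chair closure, reversible under alkoxide, should place aryl, methyl and the CH2CO2Me arm equatorial with the two ring esters syn-diaxial and bridged by potassium, which sets C10 and C5 relative to C4.

**Step 10**
Reactants: 14 ring A triester
Product: 15 trans-fused hexahydrofluorene triester (trimethyl 7-methoxy-1-methyl-2,3,4,4a,9,9a-hexahydro-1H-fluorene-1,4a,9-tricarboxylate)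
Conditions: Pd2(dba)3 (2.5 mol %), P(t-Bu)3·HBF4 (6 mol %), LiN(SiMe3)2 (2.2 equiv), PhMe, rt to 60 °C; then NaOMe (cat.), MeOH, rt
Reagents that add atoms: none
Why: Intramolecular Pd-catalysed α-arylation of the only enolisable ester (oxidative addition of zerovalent palladium to the aryl bromide, enolate binding, reductive elimination) closes ring B across the trans-diequatorial aryl and acetate arms, and methoxide equilibration of the benzylic C6–H should leave the C6 ester trans to quaternary C4.

**Step 11**
Reactants: 15 trans-fused hexahydrofluorene triester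
Product: 16 hexahydrofluorene triacid
Conditions: LiSCH2CH2CH3 (10 equiv), HMPA, rt; then 1 M HCl
Reagents that add atoms: none
Why: Thiolate SN2 dealkylation attacks the ester methyl groups instead of the hindered carbonyls (the aryl methyl ether is inert at rt) and gives the tricarboxylic acid, whose salts survive dissolving metal.

**Step 12**
Reactants: 16 hexahydrofluorene triacid
Product: 18 β,γ-enone triacid (8(9)-en-13-one), via dienol ether triacid 17 (not isolated)
Conditions: Li, NH3 (l), THF, t-BuOH, −78 to −33 °C; NH4Cl; then oxalic acid, THF/H2O, rt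
Reagents that add atoms: water, O
Why: Birch reduction of the 3,4-dialkylanisole protonates the unsubstituted positions C11 and C14 and keeps the tetrasubstituted C8=C9 bond, as with estradiol methyl ether, the carboxylates being inert; mild acid then hydrolyses the enol ether without moving the alkene.

**Step 13**
Reactants: 18 β,γ-enone triacid
Product: 20 tricyclic 8(14)-en-13-one trimethyl ester, via β,γ-enone trimethyl ester 19 (not isolated)
Conditions: Me3SiCHN2, PhMe/MeOH, 0 °C; evaporate; then 1 M HCl in MeOH, rt; aq NaHCO3
Reagents that add atoms: (trimethylsilyl)diazomethane, C[Si](C)(C)C=[N+]=[N-]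
Why: Diazoalkane esterification restores the three methyl esters, and acid-catalysed conjugation through the dienol (the 19-norsteroid protocol) should protonate C9 axially on the face anti to the C10 ester, the arrangement that keeps the C9–C11 bond near the plane of C8=C14 on the trans-fused ring B; H9 thus ends cis to H5 and the C6 ester stays trans to C4 under the equilibrating conditions.

**Step 14**
Reactants: 20 tricyclic 8(14)-en-13-one trimethyl ester
Product: 21 (13R)-allylic alcohol, hydroxyl cis to H9
Conditions: (S)-Me-CBS oxazaborolidine [(S)-1-methyl-3,3-diphenyltetrahydro-1H,3H-pyrrolo[1,2-c][1,3,2]oxazaborole] (0.2 equiv), catecholborane (1.5 equiv), PhMe, −78 °C; then MeOH, aq NaHCO3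
Reagents that add atoms: none
Why: Corey–Bakshi–Shibata reduction under catalyst control should deliver hydride to the ketone face that gives the 13R alcohol (alkenyl branch as the large group), which is the epimer with oxygen cis to H9; the esters are untouched at −78 °C.

**Step 15**
Reactants: 21 (13R)-allylic alcohol; 22 N,N-dimethylacetamide dimethyl acetal
Product: 24 C8 angular N,N-dimethylacetamide (13-ene), via ketene N,O-acetal 23 (not isolated)
Conditions: 22 (5 equiv), xylene, 140 °C, MeOH distilled off
Reagents that add atoms: none
Why: Alcohol 21 displaces a methoxy group of 22 and a further molecule of methanol is lost, giving ketene N,O-acetal 23, whose six-atom array C=C–O–C13–C14=C8 reorganises in a concerted chair-like [3,3]-sigmatropic shift that makes the C8–C15 bond, breaks C13–O and moves the ring alkene to C13=C14. The closest known reaction type is the Eschenmoser–Claisen (amide acetal) rearrangement of 3-substituted cyclohex-2-enols to angular quaternary acetamides. The shift itself closes no ring; ring D is completed only in step 17 (C16–C13). The single new stereocentre, quaternary C8, is controlled by the C13 carbinol, because the shift is suprafacial across ring C and C15 therefore lands on the face that carried oxygen, the face of H9. The step needs complete 1,3-transfer of chirality and rearrangement in preference to elimination to a diene; the short tether helps secure both, and tethered delivery is independent of the steric bias that the C6 ester on one face of C8 and the axial C10 ester on the other would impose on an external reagent.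

**Step 16**
Reactants: 24 C8 angular N,N-dimethylacetamide
Product: 25 C8 acetaldehyde (13-ene)
Conditions: Cp2Zr(H)Cl (1.6 equiv), THF, rt; then H2O/silica
Reagents that add atoms: none
Why: Cp2Zr(H)Cl adds across the amide carbonyl to a zirconated hemiaminal that releases the aldehyde on work-up (Schwartz-reagent amide reduction), leaving methyl esters and the disubstituted ring alkene alone.

**Step 17**
Reactants: 25 C8 acetaldehyde
Product: 26 17-nor-16-ketone trimethyl ester (ring D closed)
Conditions: [Rh(nbd)(dppe)]BF4 (10 mol %), H2 (brief, to free the catalyst), then Ar, ClCH2CH2Cl, 60 °C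
Reagents that add atoms: none
Why: Proposed new method: oxidative addition of the aldehyde C–H bond to cationic monovalent rhodium should give an acyl hydride of trivalent rhodium, syn hydride transfer to C14 on the tether face of the ring alkene places rhodium on C13 in a six-membered acyl rhodacycle, and C–C reductive elimination forms C16–C13, closing ring D in the bridged mode with C13 fixed by the bicyclo[3.2.1]octane geometry; the closest known reaction type is the [Rh(diphosphine)]+ cyclisation of 4-pentenals to cyclopentanones, which is favoured by 3,3-disubstitution (quaternary C8 here) but is taken here beyond its known scope to an endocyclic alkene giving a bridged ketone.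

**Step 18**
Reactants: 26 17-nor-16-ketone trimethyl ester; 27 methyltriphenylphosphonium bromide
Product: 28 16-methylene trimethyl ester (15-deoxy)
Conditions: KOt-Bu, THF, 0 °C to rt
Reagents that add atoms: none
Why: Wittig methylenation of the ketone, whose only enolisable neighbour is the C15 methylene (C13 is a bridgehead), installs C17.

**Step 19**
Reactants: 28 16-methylene trimethyl ester
Product: 29 15-epi allylic alcohol (hydroxyl anti to the C9–C11–C12 bridge)
Conditions: SeO2 (0.3 equiv), t-BuOOH (3 equiv), CH2Cl2, rt
Reagents that add atoms: selenium dioxide, O=[Se]=O (oxygen carrier); tert-butyl hydroperoxide, CC(C)(C)OO (terminal oxidant)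
Why: Selenium dioxide allylic oxidation (ene reaction, then [2,3]-sigmatropic shift) can only engage C15 because the other allylic position is the C13 bridgehead, and oxygen should arrive on the exo face of ring D, giving the 15-epimer that steps 20 and 21 invert.

**Step 20**
Reactants: 29 15-epi allylic alcohol
Product: 30 16-en-15-one trimethyl ester
Conditions: Dess–Martin periodinane, CH2Cl2, rt
Reagents that add atoms: none
Why: Dess–Martin oxidation of the allylic alcohol gives the α-methylene ketone under neutral conditions and erases the C15 configuration.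

**Step 21**
Reactants: 30 16-en-15-one trimethyl ester
Product: 31 trimethyl ester of the target (trimethyl 15-hydroxygibberell-16-ene-7,19,20-trioate, hydroxyl on the bridge side)
Conditions: NaBH4, CeCl3·7H2O, MeOH, −78 to 0 °C; aq NH4Cl
Reagents that add atoms: none
Why: Luche reduction gives 1,2-reduction of the α-methylene ketone, and hydride should approach C15 from the exo face, away from the C9–C11–C12 bridge whose axial H11 shields the endo face, placing the hydroxyl on the bridge side as in the target.

**Step 22**
Reactants: 31 trimethyl ester of the target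
Product: 32 target gibberellin (15-hydroxygibberell-16-ene-7,19,20-trioic acid)
Conditions: LiSCH2CH2CH3 (10 equiv), HMPA, rt; then dilute HCl to pH 3
Reagents that add atoms: none
Why: Thiolate SN2 demethylation cleaves all three methyl esters, including the hindered C19 and C20 esters, without touching the allylic alcohol or the exocyclic alkene.

**Compound list**

1 | dimethyl 2-methylmalonate | COC(=O)C(C)C(=O)OC | starting material
2 | 1-bromo-3-chloropropane | ClCCCBr | starting material
3 | dimethyl 2-(3-chloropropyl)-2-methylmalonate | COC(=O)C(C)(CCCCl)C(=O)OC | intermediate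
4 | (S)-5-chloro-2-(methoxycarbonyl)-2-methylpentanoic acid | ClCCC[C@@](C)(C(=O)O)C(=O)OC | intermediate
5 | (R)-5-chloro-2-(hydroxymethyl)-2-methylpentanoic acid | ClCCC[C@@](C)(C(=O)O)CO | intermediate
6 | methyl (R)-5-chloro-2-(hydroxymethyl)-2-methylpentanoate | ClCCC[C@@](C)(C(=O)OC)CO | intermediate
7 | methyl (R)-5-chloro-2-formyl-2-methylpentanoate | ClCCC[C@@](C)(C(=O)OC)C=O | intermediate
8 | methyl (triphenylphosphoranylidene)acetate | COC(=O)C=P(c1ccccc1)(c1ccccc1)c1ccccc1 | starting material
9 | dimethyl (R,E)-4-(3-chloropropyl)-4-methylpent-2-enedioate | ClCCC[C@@](C)(C(=O)OC)/C=C/C(=O)OC | intermediate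
10 | dimethyl (R,E)-4-(3-iodopropyl)-4-methylpent-2-enedioate | ICCC[C@@](C)(C(=O)OC)/C=C/C(=O)OC | intermediate
11 | 2-(2-bromo-4-methoxyphenyl)acetic acid | COc1ccc(CC(=O)O)c(Br)c1 | starting material
12 | methyl 2-(2-bromo-4-methoxyphenyl)acetate | COc1ccc(CC(=O)OC)c(Br)c1 | intermediate
13 | dimethyl (4R,E)-8-(2-bromo-4-methoxyphenyl)-4-(methoxycarbonyl)-4-methylnon-2-enedioate, both C8 (= C10) epimers | COc1ccc(c(Br)c1)C(C(=O)OC)CCC[C@@](C)(C(=O)OC)/C=C/C(=O)OC | intermediate (not isolated)
14 | ring A triester: dimethyl 1-(2-bromo-4-methoxyphenyl)-2-(2-methoxy-2-oxoethyl)-3-methylcyclohexane-1,3-dicarboxylate; aryl, 3-methyl and H2 on one ring face, the two ring esters and the acetate arm on the other; C4 as in 10 | COc1ccc(c(Br)c1)[C@]2(C(=O)OC)CCC[C@@](C)(C(=O)OC)[C@H]2CC(=O)OC | intermediate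
15 | trimethyl 7-methoxy-1-methyl-2,3,4,4a,9,9a-hexahydro-1H-fluorene-1,4a,9-tricarboxylate; trans ring fusion (H9a anti to the 4a-ester), 1- and 4a-esters cis, 9-ester cis to H9a | COc1ccc2c(c1)[C@@H](C(=O)OC)[C@H]3[C@@]2(C(=O)OC)CCC[C@@]3(C)C(=O)OC | intermediate
16 | 7-methoxy-1-methyl-2,3,4,4a,9,9a-hexahydro-1H-fluorene-1,4a,9-tricarboxylic acid, configuration of 15 | COc1ccc2c(c1)[C@@H](C(=O)O)[C@H]3[C@@]2(C(=O)O)CCC[C@@]3(C)C(=O)O | intermediate
17 | 7-methoxy-1-methyl-2,3,4,4a,5,8,9,9a-octahydro-1H-fluorene-1,4a,9-tricarboxylic acid (13-methoxy-8(9),12-diene), configuration of 15 | COC1=CCC2=C(C1)[C@@H](C(=O)O)[C@H]3[C@@]2(C(=O)O)CCC[C@@]3(C)C(=O)O | intermediate (not isolated)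
18 | 1-methyl-7-oxo-2,3,4,4a,5,6,7,8,9,9a-decahydro-1H-fluorene-1,4a,9-tricarboxylic acid (8(9)-en-13-one) | O=C1CCC2=C(C1)[C@@H](C(=O)O)[C@H]3[C@@]2(C(=O)O)CCC[C@@]3(C)C(=O)O | intermediate
19 | trimethyl ester of 18 | O=C1CCC2=C(C1)[C@@H](C(=O)OC)[C@H]3[C@@]2(C(=O)OC)CCC[C@@]3(C)C(=O)OC | intermediate (not isolated)
20 | trimethyl 1-methyl-7-oxo-2,3,4,4a,4b,5,6,7,9,9a-decahydro-1H-fluorene-1,4a,9-tricarboxylate (8(14)-en-13-one); H9 cis to H5 and anti to the C10 ester, C6 ester cis to H5 | O=C1CC[C@@H]2C(=C1)[C@@H](C(=O)OC)[C@H]3[C@@]2(C(=O)OC)CCC[C@@]3(C)C(=O)OC | intermediate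
21 | trimethyl 7-hydroxy-1-methyl-2,3,4,4a,4b,5,6,7,9,9a-decahydro-1H-fluorene-1,4a,9-tricarboxylate; 13R, hydroxyl cis to H9 on ring C | O[C@@H]1CC[C@@H]2C(=C1)[C@@H](C(=O)OC)[C@H]3[C@@]2(C(=O)OC)CCC[C@@]3(C)C(=O)OC | intermediate
22 | N,N-dimethylacetamide dimethyl acetal | COC(C)(OC)N(C)C | starting material
23 | 13-O-[1-(dimethylamino)vinyl] ether of 21 (ketene N,O-acetal) | C=C(N(C)C)O[C@@H]1CC[C@@H]2C(=C1)[C@@H](C(=O)OC)[C@H]3[C@@]2(C(=O)OC)CCC[C@@]3(C)C(=O)OC | intermediate (not isolated)
24 | trimethyl 8a-[2-(dimethylamino)-2-oxoethyl]-1-methyl-2,3,4,4a,4b,5,6,8a,9,9a-decahydro-1H-fluorene-1,4a,9-tricarboxylate (13-ene); C8 arm cis to H9 and to the C6 ester | CN(C)C(=O)C[C@]12C=CCC[C@H]1[C@]3(C(=O)OC)CCC[C@@](C)(C(=O)OC)[C@H]3[C@@H]2C(=O)OC | intermediate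
25 | 8a-(2-oxoethyl) analogue of 24 (C16 aldehyde), same configuration | O=CC[C@]12C=CCC[C@H]1[C@]3(C(=O)OC)CCC[C@@](C)(C(=O)OC)[C@H]3[C@@H]2C(=O)OC | intermediate
26 | trimethyl 16-oxo-17-norgibberellane-7,19,20-trioate, configuration of 32 at C4, C5, C6, C8, C9, C10, C13 | O=C1[C@@H]2CC[C@H]3[C@]4(C(=O)OC)CCC[C@@](C)(C(=O)OC)[C@H]4[C@H](C(=O)OC)[C@]3(C2)C1 | intermediate
27 | methyltriphenylphosphonium bromide | C[P+](c1ccccc1)(c1ccccc1)c1ccccc1.[Br-] | starting material
28 | 15-deoxy 16-methylene trimethyl ester (trimethyl gibberell-16-ene-7,19,20-trioate) | C=C1[C@@H]2CC[C@H]3[C@]4(C(=O)OC)CCC[C@@](C)(C(=O)OC)[C@H]4[C@H](C(=O)OC)[C@]3(C2)C1 | intermediate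
29 | 15-epimer of the target trimethyl ester; 15-OH on the ring D face turned away from the C9–C11–C12 bridge (syn to C6) | C=C1[C@@H]2CC[C@H]3[C@]4(C(=O)OC)CCC[C@@](C)(C(=O)OC)[C@H]4[C@H](C(=O)OC)[C@]3(C2)[C@H]1O | intermediate
30 | 15-oxo-16-ene trimethyl ester | C=C1[C@@H]2CC[C@H]3[C@]4(C(=O)OC)CCC[C@@](C)(C(=O)OC)[C@H]4[C@H](C(=O)OC)[C@]3(C2)C1=O | intermediate
31 | trimethyl 15-hydroxygibberell-16-ene-7,19,20-trioate (trimethyl ester of the target); 15-OH on the ring D face turned toward the C9–C11–C12 bridge (anti to C6) | C=C1[C@@H]2CC[C@H]3[C@]4(C(=O)OC)CCC[C@@](C)(C(=O)OC)[C@H]4[C@H](C(=O)OC)[C@]3(C2)[C@@H]1O | intermediate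
32 | target gibberellin, 15-hydroxygibberell-16-ene-7,19,20-trioic acid (15-OH on the bridge side of ring D) | C=C1[C@@H]2CC[C@H]3[C@]4(C(=O)O)CCC[C@@](C)(C(=O)O)[C@H]4[C@H](C(=O)O)[C@]3(C2)[C@@H]1O | target

**Step count**

Total: 22 steps. Longest linear sequence: 21 steps (steps 1–7, then 9–22, from dimethyl 2-methylmalonate).

**Steps most likely to fail**

1. Step 17 (bridging hydroacylation). The acyl rhodium hydride may decarbonylate, or the ring alkene may fail to insert or may migrate, so the C16–C13 bond does not form. The fallback uses known chemistry, sets out from amide 24 and returns at ketone 26. Hydroboration of 24 with catecholborane catalysed by Rh(PPh3)3Cl, which leaves the amide and the esters alone and should place boron at C13 (the alkene carbon remote from quaternary C8), followed by NaBO3 oxidation, should give the 13-hydroxy amide F1. Iodination with I2, PPh3 and imidazole gives the 13-iodo amide F2, and Cp2Zr(H)Cl reduction of the amide gives the iodo aldehyde F3. SmI2 in THF/HMPA then effects an intramolecular Barbier addition of C13 to the aldehyde carbon (the C13 configuration is lost on the way and is reset by the bridge), giving the 16-alcohol F4. Dess–Martin oxidation of this alcohol gives 26.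

2. Step 9 (alkylation–Michael annulation). Diastereocontrol at C5 may be insufficient, because an arm flanked by two quaternary carbons has only a small equatorial preference; the acetate arm would then sit cis to the aryl group and lead to the cis-fused series. The fallback sets C5 by hydride delivery instead of by the ring closure; it sets out from 14 obtained as a C5-epimer mixture and returns at 14 as one epimer. Selenation at C6, the only enolisable position (LiN(SiMe3)2, PhSeBr, −78 °C), gives the α-phenylselanyl ester F5. H2O2 oxidation and syn-elimination toward the only β-hydrogen, H5, give the exocyclic alkylidene acetate F6 (C5=C6). Copper hydride conjugate reduction (Cu(OAc)2·H2O, 1,2-bis(diphenylphosphino)benzene, polymethylhydrosiloxane, t-BuOH), which tolerates the aryl bromide, should deliver hydride to C5 from the face anti to the two axial ring esters and return 14.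

3. Step 2 (enzymatic desymmetrisation). Enantioselectivity may be low, or the sense reversed, because the 3-chloropropyl chain lies near the length at which the esterase changes its preference. The fallback is a classical resolution; it sets out from diester 3 and returns at 4 (and, for the antipode, at 6). Monosaponification of 3 (KOH, 1 equiv, MeOH) gives the racemic half-ester F7. Crystallisation of its salt with 1-phenylethylamine (enantiomer chosen to precipitate the required (S)-half-ester), the salt F8, and acidification give 4. The antipodal (R)-half-ester F9 from the mother liquor is not lost: BH3·SMe2 reduction of its acid arm gives hydroxy ester 6 directly.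

**Further compounds**

F1 | step 17 | 13-hydroxy amide (hydrate of 24 at C13, both C13 epimers) | CN(C)C(=O)C[C@]12CC(O)CC[C@H]1[C@]3(C(=O)OC)CCC[C@@](C)(C(=O)OC)[C@H]3[C@@H]2C(=O)OC
F2 | step 17 | 13-iodo amide | CN(C)C(=O)C[C@]12CC(I)CC[C@H]1[C@]3(C(=O)OC)CCC[C@@](C)(C(=O)OC)[C@H]3[C@@H]2C(=O)OC
F3 | step 17 | 13-iodo C16 aldehyde | O=CC[C@]12CC(I)CC[C@H]1[C@]3(C(=O)OC)CCC[C@@](C)(C(=O)OC)[C@H]3[C@@H]2C(=O)OC
F4 | step 17 | 17-nor-16-alcohol trimethyl ester (both C16 epimers) | OC1[C@@H]2CC[C@H]3[C@]4(C(=O)OC)CCC[C@@](C)(C(=O)OC)[C@H]4[C@H](C(=O)OC)[C@]3(C2)C1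
F5 | step 9 | C6 phenylselanyl derivative of 14 (C5 and C6 epimers) | COc1ccc(c(Br)c1)[C@]2(C(=O)OC)CCC[C@@](C)(C(=O)OC)C2C([Se]c3ccccc3)C(=O)OC
F6 | step 9 | exocyclic alkylidene acetate (C5=C6) | COc1ccc(c(Br)c1)[C@]2(C(=O)OC)CCC[C@@](C)(C(=O)OC)C2=CC(=O)OC
F7 | step 2 | racemic 5-chloro-2-(methoxycarbonyl)-2-methylpentanoic acid | ClCCCC(C)(C(=O)O)C(=O)OC
F8 | step 2 | 1-phenylethylammonium salt of 4 (one amine enantiomer, its configuration not encoded in the SMILES) | CC([NH3+])c1ccccc1.ClCCC[C@@](C)(C([O-])=O)C(=O)OC
F9 | step 2 | (R)-5-chloro-2-(methoxycarbonyl)-2-methylpentanoic acid | ClCCC[C@](C)(C(=O)O)C(=O)OC
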